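Positions follow labdane numbering (decalin C1–C10, C17 on C8, C18 and C19 on C4, C20 on C10, side chain C11–C16); β is the face of the C20 methyl group.

## The problem

The target is a normal-series labdane: a trans-fused decalin (ring A: C1–C5, C10; ring B: C5–C10). C9 carries the C11–C16 chain ending in a 2-substituted buta-1,3-diene, C8 is a tertiary carbinol (8α-OH, 8β-CH3), and the axial C19 oxygen on C4 is esterified with (Z)-4-hydroxycinnamic acid. All five stereocentres (C4, C5, C10, C9, C8) lie in one contiguous row on the bicycle; two are quaternary (C4 and C10, with C19 and C20 syn on the β face). Absolute control is therefore needed only once: if C4 is set first and can direct C10, C5 follows from C10 through the trans ring fusion, and C9 and C8 can be relayed from the rigid decalin, whose β face is shielded by C20. Three groups will not survive rough treatment: the Z-enoate (E-isomerisation by light, base or nucleophilic catalysts, most easily as the phenoxide), the conjugated diene (acid, radicals, electrophilic oxidants, heat) and the tertiary 8α-hydroxy group, which eliminates in acid and closes a tetrahydrofuran onto any electrophilic C12. This fixes the order of the late events: C12 must be coupled before the C8 oxygen exists, and the Z double bond should be the last carbon–carbon bond made. The feature that opens the skeleton is in ring B: C17 on C8 and C20 on quaternary C10 flank C9, so C6–C7–C8(C17)–C9 map onto 3-methylbut-3-en-2-one, and C5 becomes the carbonyl carbon of a ring A cyclohexanone whose C4 is already quaternary (CH3 and C19) and which can therefore enolise only towards C10.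

## Retrosynthesis

**Z-enoate.** In 28 the first bond cut is the Cα=Cβ double bond of the coumarate, not the ester C–O bond. 28 comes from its aryl silyl ether 27, and 27 from phosphonoacetate 25 and aldehyde 26 by a Z-selective olefination. Acylation with a preformed Z-cinnamic acid is rejected because the acid would have to be activated with a nucleophilic catalyst to reach the neopentyl C19 alcohol, conditions under which it isomerises. An ynoate with semihydrogenation is rejected because of the diene. 25 is cut at the ester C–O bond into diol 23 and phosphonoacetic acid 24, an acid with no geometry to lose. The forward steps must acylate the primary C19 hydroxyl beside the tertiary C8 hydroxyl and form the alkene under kinetic control.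

**C8 carbinol.** Diol 23 is the desilylated form of 22. In 22 the C8–O and C7–H bonds are traced through the 7α,8α-epoxide 21 to the C7=C8 double bond of triene 20. The neighbouring cut, C8–C17 (methyl addition to an 8-ketone), is rejected: the nucleophile would enter equatorially from the α face and give the 8β-alcohol. An alkene is instead oxidised from the α face and puts the oxygen where it belongs. The precursor has one stereocentre less and no tertiary alcohol. The forward steps must epoxidise the ring alkene beside the diene and deliver hydride to C7.

**Diene.** Triene 20 is cut at C12–C13 into iodide 19 and a buta-1,3-dien-2-yl nucleophile; 19 comes from alcohol 18 and 18 from ester 17. The cut is placed before the C8 oxygen is introduced, because an 8α-alkoxide and a C12 leaving group would close the tetrahydrofuran. The price is that the diene must survive the epoxidation and everything after it. Building the diene from an alkyne by enyne metathesis costs one more step and is kept in reserve. Ester 17 is far simpler: no diene, an ordinary ester.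

**C9 side chain.** Ester 17 is cut at C9–C11 by a Claisen retron: the C7=C8 double bond and the C12 carbonyl lead to allylic alcohol 14 (7β-OH, C8=C9) through mixed orthoester 15 and ketene acetal 16. The competing cut, conjugate addition to C9 of enone 13, would bring the carbon in axially from the α face and give the 9-epimer. The sigmatropic route transfers the configuration of C7, easily set by reduction, to the β face of C9, and leaves exactly the C7=C8 alkene the carbinol plan needs. The precursor has no side chain. The forward reaction must form a bond next to quaternary C10 on the face of C20.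

**Adjusting ring B.** Alcohol 14 comes from enone 13 by 1,2-reduction, 13 from saturated ketone 11 through silyl enol ether 12, and 11 from enone 10 by dissolving-metal reduction. No skeletal bond is cut. These steps set C5 and move the unsaturation from C5=C6 to C8=C9; they are the price of the C7 carbonyl that the annulation leaves behind.

**Ring B (key disconnection).** Enone 10 is cut at C9–C10 and C5=C6 into ring A ketone 6 and 3-methylbut-3-en-2-one 7, via Michael adduct 8 and ketol 9. The neighbouring order, annulating ring A onto a ring B ketone, would set C10 first and leave the C4 quaternary centre, with its two different substituents, to a late alkylation of a hindered bicyclic ketone. Here C4 is made first on a monocycle, where catalysis can reach it. One ring, two skeletal bonds and one stereocentre are removed, and the precursors are a monocyclic ketone and a commercial enone. The forward reaction must attack C10 anti to the C19 arm and close onto a carbonyl flanked by two quaternary carbons.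

**Ring A ketone.** Ketone 6 is cut at C10–C20 (enolate methylation) to 5, the silyl ether of 4. Alcohol 4 is cut at C4–C19 into silyl enol ether 2 and formaldehyde 3, a catalytic enantioselective hydroxymethylation. Enol ether 2 comes from 2-methylcyclohexanone 1. The C20 methyl is deliberately added after C4 is set. The enol ether of 2,6-dimethylcyclohexanone would be a racemate with a stereocentre beside the reacting π system, and the catalyst would have to override it in one enantiomer. Enol ether 2 is achiral, at the cost of one trivial step.

## Roads not taken

**Alternative 1:** Diene last by ethylene enyne metathesis. The cut removes the two terminal methylene carbons (C13=C16 and C14=C15) and leads to the terminal alkyne A2 and ethylene. Forward, A2 and ethylene react over second-generation Grubbs catalyst to give the 8α-hydroxy diene A1 (C19 tert-butyldimethylsilyl ether).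
- Merits: the most fragile carbon fragment is made under neutral conditions as late as possible, a free tertiary alcohol is tolerated, and an alkyne is inert to peracid and hydride, so the chemoselectivity question of the epoxidation does not arise.
- Weak points: this is an end-game tactic. All five stereocentres and ring B are already contained in A2, so it does not say how the core is made. It also needs a C12 electrophile and an acetylide, one step more than direct coupling of the diene.
- Comparison: for the diene alone this road is as good as the chosen one and safer in the oxidation step. The chosen plan sets against it a shorter sequence (one coupling instead of alkynylation plus metathesis), and it keeps the metathesis as the fallback for step 14.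

**Alternative 2:** Ring B by lactone-terminated cationic closure. The cut is C9–C10 and O–C8; the precursor is the monocyclic (E)-alkenoic acid A4. Forward, protonation of the C5=C10 alkene gives the C10 cation, C9 of the C8=C9 alkene attacks it, and the carboxyl captures C8, giving the trans-fused 8α,12-lactone A3 (C19 acetate).
- Merits: two bonds, ring B, the C8 oxygen and up to four stereocentres form in one step, and C12 arrives at a useful oxidation level. On paper this reaches the bicycle in far fewer steps than the seven that lead here from 6 to 17, and it is well known for gem-dimethyl analogues.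
- Weak points:
  - The only stereocentre of A4 is C4, whose substituents (CH3 and CH2OAc) differ little, so nothing in the chair-like cationic transition state ensures that C5, C10 and C9 form in the right sense relative to C4.
  - The C19 acetoxy group is 1,3 to the C10 cation and can participate or ionise in strong acid.
  - A4 itself needs an enantioselective route to a C4-quaternary cyclohexene with a defined trisubstituted alkene.
  - Opening A3 towards the diene creates a C12 electrophile beside the 8α-oxygen, the tetrahydrofuran problem.
- Comparison: this road is clearly shorter. The chosen plan sets against it that every stereocentre is set in a separate, correctable step, that no strong acid is used, and that the C8 carbinol appears only after C12 has been coupled.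

**Alternative 3:** Ring A from podocarpic acid, ring B by ketyl–enoate closure. The cut is C8–C9; the precursor is the keto enoate A6, to be carved out of podocarpic acid A7. Forward, SmI2 (divalent samarium) reduces the C8 methyl ketone to a ketyl that adds to the enoate β-carbon C9 (6-exo-trig), giving the 8α-hydroxy diester A5.
- Merits: C4, C5 and C10 come from the chiral pool with the right absolute configuration and with C19 already oxidised. There is no question of enantiomeric purity and no C10 epimer. In this respect the road is better than the chosen one. The radical closure makes the carbinol and C9 in one mild step.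
- Weak points:
  - Degrading the aromatic ring and ring B of A7 down to A6 is long and oxidative.
  - The two ester groups of A5 must later be told apart.
  - The ketyl closure must place OH on the α face and the chain on the β face relative to C10, which rests on a transition-state preference, not a rule.
  - The starting acid is a scarce natural product available in one enantiomeric series only.
- Comparison: the chosen plan sets against the better stereochemical security of this road cheap achiral starting materials, access to either enantiomer, and a forward, non-degradative sequence.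

Key step: step 5

Assumption: the enantiomer of the bipyridine ligand in step 2 is the one that gives (R)-4; both ligand enantiomers are accessible, so the sense of induction only decides which is used.
Assumption: acid 24, the free acid of the commercial Z-selective olefination reagent, is taken as a catalogue compound.

## Route

Step 1
Reactants: 1 2-methylcyclohexanone
Product: 2 1-methyl-2-(trimethylsilyloxy)cyclohex-1-ene
Conditions: TMSCl, NaI, Et3N, MeCN, rt
Reagents that add atoms: chlorotrimethylsilane, C[Si](C)(C)Cl
Why: Silyl enol ether formation under equilibrating conditions (iodotrimethylsilane made in situ, amine base) favours the tetrasubstituted enol ether; the minor trisubstituted isomer is carried on and its hydroxymethylation product is separated after step 2.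

Step 2
Reactants: 2 1-methyl-2-(trimethylsilyloxy)cyclohex-1-ene; 3 formaldehyde (aqueous)
Product: 4 (R)-2-(hydroxymethyl)-2-methylcyclohexan-1-one
Conditions: Sc(OTf)3 (10 mol %), chiral 6,6'-bis(1-hydroxy-2,2-dimethylpropyl)-2,2'-bipyridine (12 mol %), aq. HCHO, DME–H2O, −20 °C
Reagents that add atoms: none
Why: Catalytic enantioselective Mukaiyama aldol reaction with formaldehyde (hydroxymethylation), known for tetrasubstituted silyl enol ethers of cyclic ketones. The chiral Sc(OTf)3–bipyridine complex binds formaldehyde and the achiral enol ether attacks one enantioface, so the quaternary C4 centre is set as (R) by the catalyst alone.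

Step 3
Reactants: 4 (R)-2-(hydroxymethyl)-2-methylcyclohexan-1-one
Product: 5 (R)-2-methyl-2-[(triisopropylsilyloxy)methyl]cyclohexan-1-one
Conditions: TIPSCl, imidazole, DMF, rt
Reagents that add atoms: chlorotriisopropylsilane, CC(C)[Si](Cl)(C(C)C)C(C)C
Why: Silylation of a primary alcohol under mild base that does not provoke retro-aldol cleavage. The triisopropylsilyl ether withstands alkoxide, Li/NH3, LiAlH4 and peracid, and its bulk serves the facial bias in step 5.

Step 4
Reactants: 5 (R)-2-methyl-2-[(triisopropylsilyloxy)methyl]cyclohexan-1-one
Product: 6 (2R)-2,6-dimethyl-2-[(triisopropylsilyloxy)methyl]cyclohexan-1-one (both C6 epimers)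
Conditions: LiN(iPr)2, THF, −78 °C; MeI, −78 → 0 °C
Reagents that add atoms: iodomethane, CI
Why: Enolate alkylation: with the other α-carbon quaternary, deprotonation can occur only at C10, and methylation there installs C20. The new centre forms as a mixture, which does not matter because it becomes the enolate carbon in step 5.

Step 5
Reactants: 6 (2R)-2,6-dimethyl-2-[(triisopropylsilyloxy)methyl]cyclohexan-1-one; 7 3-methylbut-3-en-2-one
Product: 10 19-(triisopropylsilyloxy)-11,12,13,14,15,16-hexanorlabd-5-en-7-one (bicyclic enone; 10β-CH3 cis to 4β-CH2OSi(iPr)3; C8 epimers), via Michael adduct diketone 8 (not isolated), via ketol 9 (not isolated)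
Conditions: KOt-Bu (cat.), t-BuOH–THF, 0 °C → rt; then NaOMe, MeOH, 60 °C
Reagents that add atoms: none
Why: Catalytic tert-butoxide forms the only enolate that 6 can give (C4 has no hydrogen), the C5–C10 enolate, which adds to the unsubstituted β-carbon of 7 (Michael addition) and so forms C9–C10 and the quaternary C10 of diketone 8. Methoxide in warm methanol then enolises the methyl ketone at C6, which adds to the C5 carbonyl to give ketol 9, and E1cB loss of water gives enone 10 with the C5=C6 bond. The closest known reaction type is the Robinson annulation of 2,2,6-trisubstituted cyclohexanones with α-substituted vinyl ketones. Ring B closes by a 6-(enolexo)-exo-trig aldol addition; the other enolate of the side chain, at C8, could only close a four-membered ring. The new stereocentre C10 is controlled by C4: the acceptor enters axially at C10 and is then syn-axial to one C4 substituent, which costs less when that is the methyl group than when it is the branched silyloxymethyl arm, so the chain ends anti to C19 and C20 cis to C19. The step needs this facial selectivity and no other, since regiochemistry is fixed by the quaternary C4; the C10 epimer is a diastereomer of 10 and is removed by chromatography without loss of enantiomeric purity. C8 forms as an epimeric mixture, which is of no consequence because it becomes trigonal in step 7.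

Step 6
Reactants: 10 19-(triisopropylsilyloxy)-11,12,13,14,15,16-hexanorlabd-5-en-7-one
Product: 11 19-(triisopropylsilyloxy)-11,12,13,14,15,16-hexanorlabdan-7-one (5α-H, trans-decalin; C8 epimers)
Conditions: Li, NH3(l), THF, t-BuOH (1 equiv), −78 °C; NH4Cl
Reagents that add atoms: none
Why: Dissolving-metal (Birch-type) reduction of an enone: the β-carbon C5 is protonated axially from the α face, anti to C20, which sets the 5α-hydrogen and the trans ring fusion. The silyl ether is inert.

Step 7
Reactants: 11 19-(triisopropylsilyloxy)-11,12,13,14,15,16-hexanorlabdan-7-one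
Product: 12 7-(trimethylsilyloxy)-19-(triisopropylsilyloxy)-11,12,13,14,15,16-hexanorlabd-7-ene
Conditions: TMSCl, NaI, Et3N, MeCN, rt → 40 °C
Reagents that add atoms: chlorotrimethylsilane, C[Si](C)(C)Cl
Why: Thermodynamic silyl enol ether formation favours the tetrasubstituted C7=C8 enol ether. Any C6=C7 isomer is harmless, because step 8 would turn it back into enone 10, which is recycled.

Step 8
Reactants: 12 7-(trimethylsilyloxy)-19-(triisopropylsilyloxy)-11,12,13,14,15,16-hexanorlabd-7-ene
Product: 13 19-(triisopropylsilyloxy)-11,12,13,14,15,16-hexanorlabd-8-en-7-one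
Conditions: Pd(OAc)2 (1.1 equiv), MeCN, rt
Reagents that add atoms: none
Why: Saegusa oxidation: the palladium enolate bound at C8 undergoes syn β-hydride elimination of the axial C9 hydrogen and releases zerovalent palladium, giving the endocyclic, conjugated α-methyl enone.

Step 9
Reactants: 13 19-(triisopropylsilyloxy)-11,12,13,14,15,16-hexanorlabd-8-en-7-one
Product: 14 19-(triisopropylsilyloxy)-11,12,13,14,15,16-hexanorlabd-8-en-7β-ol
Conditions: NaBH4, CeCl3·7H2O, MeOH, −78 → 0 °C
Reagents that add atoms: none
Why: Luche reduction gives clean 1,2-reduction. Hydride adds axially from the α face of the C7 carbonyl, so the pseudoequatorial 7β-alcohol results, the configuration step 10 needs.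

Step 10
Reactants: 14 19-(triisopropylsilyloxy)-11,12,13,14,15,16-hexanorlabd-8-en-7β-ol
Product: 17 ethyl 19-(triisopropylsilyloxy)-13,14,15,16-tetranorlabd-7-en-12-oate (9β-CH2CO2Et; 9α-H), via mixed orthoester 15 (not isolated), via ketene acetal 16 (not isolated)
Conditions: MeC(OEt)3, EtCO2H (cat.), xylene, 140 °C
Reagents that add atoms: triethyl orthoacetate, CC(OCC)(OCC)OCC
Why: Johnson–Claisen rearrangement: alcohol exchange gives 15, loss of ethanol gives ketene acetal 16, and the [3,3]-sigmatropic shift forms C9–C11 on the face of the breaking C7–O bond. The 7β-oxygen is thus translated into the 9β-chain (9α-H) and the double bond moves to C7=C8, as in the known rearrangements of pseudoequatorial steroidal allylic alcohols next to an angular methyl group.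

Step 11
Reactants: 17 ethyl 19-(triisopropylsilyloxy)-13,14,15,16-tetranorlabd-7-en-12-oate
Product: 18 19-(triisopropylsilyloxy)-13,14,15,16-tetranorlabd-7-en-12-ol
Conditions: LiAlH4, THF, 0 °C
Reagents that add atoms: none
Why: Hydride reduction of the ester to the primary alcohol; the isolated trisubstituted alkene and the silyl ether do not react.

Step 12
Reactants: 18 19-(triisopropylsilyloxy)-13,14,15,16-tetranorlabd-7-en-12-ol
Product: 19 12-iodo-19-(triisopropylsilyloxy)-13,14,15,16-tetranorlabd-7-ene
Conditions: I2, PPh3, imidazole, CH2Cl2, 0 °C → rt
Reagents that add atoms: iodine, II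
Why: Appel-type iodination of a primary alcohol by SN2 displacement of the alkoxyphosphonium group. The C8 oxygen does not yet exist, so no cyclic ether can form.

Step 13
Reactants: 19 12-iodo-19-(triisopropylsilyloxy)-13,14,15,16-tetranorlabd-7-ene
Product: 20 19-(triisopropylsilyloxy)labda-7,13(16),14-triene
Conditions: buta-1,3-dien-2-ylmagnesium chloride (from 2-chlorobuta-1,3-diene, Mg, THF), Li2CuCl4 (cat.), THF, −10 °C → rt
Reagents that add atoms: buta-1,3-dien-2-ylmagnesium chloride, C=CC(=C)[Mg]Cl (prepared from 2-chlorobuta-1,3-diene, C=CC(Cl)=C)
Why: Copper-catalysed cross-coupling of a primary alkyl iodide with the chloroprene-derived Grignard reagent, a known route to 2-alkylbuta-1,3-dienes. It forms C12–C13 and completes the side chain.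

Step 14
Reactants: 20 19-(triisopropylsilyloxy)labda-7,13(16),14-triene
Product: 21 7α,8α-epoxy-19-(triisopropylsilyloxy)labda-13(16),14-diene
Conditions: mCPBA (1.0 equiv), NaHCO3, CH2Cl2, −20 → 0 °C
Reagents that add atoms: 3-chloroperoxybenzoic acid, OOC(=O)c1cccc(Cl)c1
Why: Peracid (Prilezhaev) epoxidation is fastest at the most electron-rich alkene, the trisubstituted C7=C8 bond, as in the selective epoxidation of the trisubstituted alkene of myrcene. The reagent approaches from the α face, away from C20 and the 9β-chain, which sets the oxygen on C8 as α.

Step 15
Reactants: 21 7α,8α-epoxy-19-(triisopropylsilyloxy)labda-13(16),14-diene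
Product: 22 19-(triisopropylsilyloxy)labda-13(16),14-dien-8α-ol
Conditions: LiAlH4, THF, reflux
Reagents that add atoms: none
Why: Hydride opens the trisubstituted epoxide by SN2 attack at the secondary C7 and leaves the C8–O bond untouched, giving the tertiary 8α-alcohol with 8β-CH3, as in the reduction of 7α,8α-epoxydrimanes. The diene is inert to LiAlH4.

Step 16
Reactants: 22 19-(triisopropylsilyloxy)labda-13(16),14-dien-8α-ol
Product: 23 labda-13(16),14-diene-8α,19-diol
Conditions: Bu4NF, THF, rt → 45 °C
Reagents that add atoms: none
Why: Fluoride cleavage of the silyl ether frees the C19 alcohol; the diene and the tertiary alcohol are not affected.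

Step 17
Reactants: 23 labda-13(16),14-diene-8α,19-diol; 24 [bis(2,2,2-trifluoroethoxy)phosphoryl]acetic acid
Product: 25 8α-hydroxylabda-13(16),14-dien-19-yl [bis(2,2,2-trifluoroethoxy)phosphoryl]acetate
Conditions: DCC, DMAP (cat.), CH2Cl2, 0 °C → rt
Reagents that add atoms: none
Why: Carbodiimide (Steglich) esterification: the primary C19 alcohol, although neopentyl, is acylated, while the tertiary, axially flanked 8α-alcohol is not. Phosphonoacetic acids are activated very readily by carbodiimides, which helps with the hindered alcohol, and the acid has no geometry to lose.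

Step 18
Reactants: 25 8α-hydroxylabda-13(16),14-dien-19-yl [bis(2,2,2-trifluoroethoxy)phosphoryl]acetate; 26 4-(tert-butyldimethylsilyloxy)benzaldehyde
Product: 27 8α-hydroxylabda-13(16),14-dien-19-yl (Z)-3-[4-(tert-butyldimethylsilyloxy)phenyl]prop-2-enoate
Conditions: KN(SiMe3)2 (1.0 equiv), 18-crown-6, THF, −78 °C; then 26, −78 °C
Reagents that add atoms: none
Why: Still–Gennari variant of the Horner–Wadsworth–Emmons reaction: the trifluoroethyl phosphonate with a dissociated potassium counter-ion eliminates fast from the kinetically formed adduct and gives the (Z)-enoate. One equivalent of base deprotonates only the phosphonate, not the tertiary alcohol.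

Step 19
Reactants: 27 8α-hydroxylabda-13(16),14-dien-19-yl (Z)-3-[4-(tert-butyldimethylsilyloxy)phenyl]prop-2-enoate
Product: 28 8α-hydroxylabda-13(16),14-dien-19-yl (Z)-3-(4-hydroxyphenyl)prop-2-enoate (target)
Conditions: Bu4NF, AcOH, THF, 0 °C, dark
Reagents that add atoms: none
Why: Buffered fluoride removes the aryl silyl ether quickly at 0 °C. Acetic acid keeps the phenol protonated, avoiding the phenoxide that would ease Z-to-E isomerisation, and light is excluded for the same reason.

## Compound list

1 | 2-methylcyclohexanone (racemic) | CC1CCCCC1=O | starting material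
2 | 1-methyl-2-(trimethylsilyloxy)cyclohex-1-ene | CC1=C(O[Si](C)(C)C)CCCC1 | intermediate
3 | formaldehyde (aqueous solution) | C=O | starting material
4 | (R)-2-(hydroxymethyl)-2-methylcyclohexan-1-one | O=C1CCCC[C@]1(C)CO | intermediate
5 | (R)-2-methyl-2-[(triisopropylsilyloxy)methyl]cyclohexan-1-one | O=C1CCCC[C@]1(C)CO[Si](C(C)C)(C(C)C)C(C)C | intermediate
6 | (2R)-2,6-dimethyl-2-[(triisopropylsilyloxy)methyl]cyclohexan-1-one, both C6 epimers | CC1CCC[C@](C)(CO[Si](C(C)C)(C(C)C)C(C)C)C1=O | intermediate
7 | 3-methylbut-3-en-2-one | CC(=O)C(C)=C | starting material
8 | Michael adduct: 2,6-dimethyl-6-(2-methyl-3-oxobutyl)-2-[(triisopropylsilyloxy)methyl]cyclohexan-1-one, oxobutyl chain trans to the silyloxymethyl group (formed in the flask, not isolated) | CC(=O)C(C)C[C@@]1(C)CCC[C@](C)(CO[Si](C(C)C)(C(C)C)C(C)C)C1=O | intermediate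
9 | ketol: 5-hydroxy-19-(triisopropylsilyloxy)-11,12,13,14,15,16-hexanorlabdan-7-one (formed in the flask, not isolated) | CC1C[C@@]2(C)CCC[C@](C)(CO[Si](C(C)C)(C(C)C)C(C)C)C2(O)CC1=O | intermediate
10 | 19-(triisopropylsilyloxy)-11,12,13,14,15,16-hexanorlabd-5-en-7-one (4α-CH3, 4β-CH2OSi(iPr)3, 10β-CH3; C8 epimers) | CC1C[C@@]2(C)CCC[C@](C)(CO[Si](C(C)C)(C(C)C)C(C)C)C2=CC1=O | intermediate
11 | 19-(triisopropylsilyloxy)-11,12,13,14,15,16-hexanorlabdan-7-one (5α-H; C8 epimers) | CC1C[C@@]2(C)CCC[C@](C)(CO[Si](C(C)C)(C(C)C)C(C)C)[C@@H]2CC1=O | intermediate
12 | 7-(trimethylsilyloxy)-19-(triisopropylsilyloxy)-11,12,13,14,15,16-hexanorlabd-7-ene | C1[C@@]2(C)CCC[C@](C)(CO[Si](C(C)C)(C(C)C)C(C)C)[C@@H]2CC(O[Si](C)(C)C)=C1C | intermediate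
13 | 19-(triisopropylsilyloxy)-11,12,13,14,15,16-hexanorlabd-8-en-7-one | CC1=C[C@@]2(C)CCC[C@](C)(CO[Si](C(C)C)(C(C)C)C(C)C)[C@@H]2CC1=O | intermediate
14 | 19-(triisopropylsilyloxy)-11,12,13,14,15,16-hexanorlabd-8-en-7β-ol | CC1=C[C@@]2(C)CCC[C@](C)(CO[Si](C(C)C)(C(C)C)C(C)C)[C@@H]2C[C@@H]1O | intermediate
15 | mixed orthoester: 7β-(1,1-diethoxyethoxy)-19-(triisopropylsilyloxy)-11,12,13,14,15,16-hexanorlabd-8-ene (formed in the flask, not isolated) | CC1=C[C@@]2(C)CCC[C@](C)(CO[Si](C(C)C)(C(C)C)C(C)C)[C@@H]2C[C@@H]1OC(C)(OCC)OCC | intermediate
16 | ketene acetal: 7β-(1-ethoxyethenyloxy)-19-(triisopropylsilyloxy)-11,12,13,14,15,16-hexanorlabd-8-ene (formed in the flask, not isolated) | CC1=C[C@@]2(C)CCC[C@](C)(CO[Si](C(C)C)(C(C)C)C(C)C)[C@@H]2C[C@@H]1OC(=C)OCC | intermediate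
17 | ethyl 19-(triisopropylsilyloxy)-13,14,15,16-tetranorlabd-7-en-12-oate (9β-chain, 9α-H) | CCOC(=O)C[C@@H]1[C@@]2(C)CCC[C@](C)(CO[Si](C(C)C)(C(C)C)C(C)C)[C@@H]2CC=C1C | intermediate
18 | 19-(triisopropylsilyloxy)-13,14,15,16-tetranorlabd-7-en-12-ol | OCC[C@@H]1[C@@]2(C)CCC[C@](C)(CO[Si](C(C)C)(C(C)C)C(C)C)[C@@H]2CC=C1C | intermediate
19 | 12-iodo-19-(triisopropylsilyloxy)-13,14,15,16-tetranorlabd-7-ene | ICC[C@@H]1[C@@]2(C)CCC[C@](C)(CO[Si](C(C)C)(C(C)C)C(C)C)[C@@H]2CC=C1C | intermediate
20 | 19-(triisopropylsilyloxy)labda-7,13(16),14-triene | C=CC(=C)CC[C@@H]1[C@@]2(C)CCC[C@](C)(CO[Si](C(C)C)(C(C)C)C(C)C)[C@@H]2CC=C1C | intermediate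
21 | 7α,8α-epoxy-19-(triisopropylsilyloxy)labda-13(16),14-diene | C=CC(=C)CC[C@@H]1[C@@]2(C)CCC[C@](C)(CO[Si](C(C)C)(C(C)C)C(C)C)[C@@H]2C[C@H]3O[C@@]13C | intermediate
22 | 19-(triisopropylsilyloxy)labda-13(16),14-dien-8α-ol | C=CC(=C)CC[C@@H]1[C@@]2(C)CCC[C@](C)(CO[Si](C(C)C)(C(C)C)C(C)C)[C@@H]2CC[C@@]1(C)O | intermediate
23 | labda-13(16),14-diene-8α,19-diol | C=CC(=C)CC[C@@H]1[C@@]2(C)CCC[C@](C)(CO)[C@@H]2CC[C@@]1(C)O | intermediate
24 | [bis(2,2,2-trifluoroethoxy)phosphoryl]acetic acid | OC(=O)CP(=O)(OCC(F)(F)F)OCC(F)(F)F | starting material
25 | 8α-hydroxylabda-13(16),14-dien-19-yl [bis(2,2,2-trifluoroethoxy)phosphoryl]acetate | C=CC(=C)CC[C@@H]1[C@@]2(C)CCC[C@](C)(COC(=O)CP(=O)(OCC(F)(F)F)OCC(F)(F)F)[C@@H]2CC[C@@]1(C)O | intermediate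
26 | 4-(tert-butyldimethylsilyloxy)benzaldehyde | O=Cc1ccc(O[Si](C)(C)C(C)(C)C)cc1 | starting material
27 | 8α-hydroxylabda-13(16),14-dien-19-yl (Z)-3-[4-(tert-butyldimethylsilyloxy)phenyl]prop-2-enoate | C=CC(=C)CC[C@@H]1[C@@]2(C)CCC[C@](C)(COC(=O)/C=C\c3ccc(O[Si](C)(C)C(C)(C)C)cc3)[C@@H]2CC[C@@]1(C)O | intermediate
28 | 8α-hydroxylabda-13(16),14-dien-19-yl (Z)-3-(4-hydroxyphenyl)prop-2-enoate (CNP0197278.1) | C=CC(=C)CC[C@@H]1[C@@]2(C)CCC[C@](C)(COC(=O)/C=C\c3ccc(O)cc3)[C@@H]2CC[C@@]1(C)O | target

## Step count and least certain steps

Total: 19 steps. Longest linear sequence: 19 steps (1 → 28); compounds 3, 7, 24 and 26 enter as purchased materials.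

**Step 5 (key step).** Most likely to fail through poor facial selectivity at C10, because the two C4 substituents differ only moderately in effective size near the ring. The second risk is stalling of the aldol closure at the C5 carbonyl, which sits between two quaternary carbons, so that retro-Michael loss of 7 and its polymerisation take over. Fallback, setting out from 6: deprotonation and silylation (LiN(iPr)2, TMSCl) give the trimethylsilyl enol ether of 6, F1. Its Mukaiyama–Michael addition to 7 with TiCl4 in CH2Cl2 at −78 °C is irreversible and proceeds through an open transition state in which the bulky acceptor–TiCl4 complex must avoid the silyloxymethyl arm; it gives diketone 8 as an isolated compound. Diketone 8 is then cyclised and dehydrated in a separate operation (KOH, MeOH, or TsOH in toluene with removal of water), and the route is rejoined at 10.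

**Step 2.** Most likely to fail through insufficient enantioselectivity with a fully aliphatic tetrasubstituted enol ether, and through competing hydrolysis of 2 in the aqueous medium. Fallback, setting out from 2: hydroxymethylation with Sc(OTf)3 alone gives racemic 2-(hydroxymethyl)-2-methylcyclohexan-1-one F2, which is resolved by preparative chromatography on a chiral stationary phase. The (R)-enantiomer is 4, where the route is rejoined.

**Step 7 (with step 8).** Most likely to fail through enolisation towards C6 instead of C8, and then, in step 8, through β-hydride elimination into the C17 methyl group to give the exocyclic enone. Fallback, setting out from 11: chlorination at the more substituted α-carbon with SO2Cl2 (CH2Cl2, 0 °C) gives the 8-chloro ketone F3. Dehydrochlorination with LiBr and Li2CO3 in DMF gives the conjugated endocyclic enone, and the route is rejoined at 13.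

**Step 10.** Most likely to fail through acid-promoted elimination of the allylic alcohol to a ring diene at 140 °C, and through slow rearrangement because the new bond forms beside quaternary C10 on the face of C20. Fallback, setting out from 14: acetylation (Ac2O, pyridine) gives the 7β-acetate F4. Ireland–Claisen rearrangement (LiN(iPr)2, TMSCl, THF, −78 °C, then warming) proceeds under basic conditions with the same facial transfer and gives, after aqueous work-up, the C12 carboxylic acid F5. LiAlH4 reduces F5 to the alcohol, and the route is rejoined at 18.

**Step 14.** Most likely to fail through loss of chemoselectivity, that is, epoxidation of the 1,1-disubstituted diene terminus beside or instead of the hindered ring alkene. Fallback, setting out from 19: displacement with lithium acetylide–ethylenediamine complex (LiC≡CH·H2NCH2CH2NH2, DMSO) gives the terminal alkyne F6, which is inert to peracid. mCPBA gives the 7α,8α-epoxy alkyne F7, LiAlH4 gives the 8α-hydroxy alkyne F8, and enyne metathesis with ethylene over second-generation Grubbs catalyst builds the diene. The route is rejoined at 22.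

## Further compounds

F1 | step 5 | (R)-trimethyl{[2,6-dimethyl-6-[(triisopropylsilyloxy)methyl]cyclohex-1-en-1-yl]oxy}silane | CC1=C(O[Si](C)(C)C)[C@@](C)(CO[Si](C(C)C)(C(C)C)C(C)C)CCC1
F2 | step 2 | racemic 2-(hydroxymethyl)-2-methylcyclohexan-1-one | O=C1CCCCC1(C)CO
F3 | step 7 | 8-chloro-19-(triisopropylsilyloxy)-11,12,13,14,15,16-hexanorlabdan-7-one | CC1(Cl)C[C@@]2(C)CCC[C@](C)(CO[Si](C(C)C)(C(C)C)C(C)C)[C@@H]2CC1=O
F4 | step 10 | 19-(triisopropylsilyloxy)-11,12,13,14,15,16-hexanorlabd-8-en-7β-yl acetate | CC1=C[C@@]2(C)CCC[C@](C)(CO[Si](C(C)C)(C(C)C)C(C)C)[C@@H]2C[C@@H]1OC(C)=O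
F5 | step 10 | 19-(triisopropylsilyloxy)-13,14,15,16-tetranorlabd-7-en-12-oic acid | OC(=O)C[C@@H]1[C@@]2(C)CCC[C@](C)(CO[Si](C(C)C)(C(C)C)C(C)C)[C@@H]2CC=C1C
F6 | step 14 | 19-(triisopropylsilyloxy)-15,16-dinorlabd-7-en-13-yne | C#CCC[C@@H]1[C@@]2(C)CCC[C@](C)(CO[Si](C(C)C)(C(C)C)C(C)C)[C@@H]2CC=C1C
F7 | step 14 | 7α,8α-epoxy-19-(triisopropylsilyloxy)-15,16-dinorlabd-13-yne | C#CCC[C@@H]1[C@@]2(C)CCC[C@](C)(CO[Si](C(C)C)(C(C)C)C(C)C)[C@@H]2C[C@H]3O[C@@]13C
F8 | step 14 | 19-(triisopropylsilyloxy)-15,16-dinorlabd-13-yn-8α-ol | C#CCC[C@@H]1[C@@]2(C)CCC[C@](C)(CO[Si](C(C)C)(C(C)C)C(C)C)[C@@H]2CC[C@@]1(C)O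
A1 | alternative 1 | 19-(tert-butyldimethylsilyloxy)labda-13(16),14-dien-8α-ol | C=CC(=C)CC[C@@H]1[C@@]2(C)CCC[C@](C)(CO[Si](C)(C)C(C)(C)C)[C@@H]2CC[C@@]1(C)O
A2 | alternative 1 | 19-(tert-butyldimethylsilyloxy)-15,16-dinorlabd-13-yn-8α-ol | C#CCC[C@@H]1[C@@]2(C)CCC[C@](C)(CO[Si](C)(C)C(C)(C)C)[C@@H]2CC[C@@]1(C)O
A3 | alternative 2 | 19-acetoxy-13,14,15,16-tetranorlabdan-8α,12-olide | O=C1C[C@@H]2[C@@]3(C)CCC[C@](C)(COC(C)=O)[C@@H]3CC[C@@]2(C)O1
A4 | alternative 2 | (E)-6-[6-(acetoxymethyl)-2,6-dimethylcyclohex-1-en-1-yl]-4-methylhex-3-enoic acid, ring C6 configured as C4 of the target | CC1=C(CC/C(C)=C/CC(O)=O)[C@@](C)(COC(C)=O)CCC1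
A5 | alternative 3 | dimethyl 8α-hydroxy-13,14,15,16-tetranorlabdane-12,19-dioate | COC(=O)C[C@@H]1[C@@]2(C)CCC[C@](C)(C(=O)OC)[C@@H]2CC[C@@]1(C)O
A6 | alternative 3 | dimethyl (E)-8-oxo-8,9-seco-13,14,15,16-tetranorlabd-9(11)-ene-12,19-dioate | COC(=O)/C=C/[C@@]1(C)CCC[C@](C)(C(=O)OC)[C@@H]1CCC(C)=O
A7 | alternative 3 | podocarpic acid (12-hydroxypodocarpa-8,11,13-trien-19-oic acid) | Oc1ccc2c(c1)[C@@]1(C)CCC[C@](C)(C(=O)O)[C@@H]1CC2
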